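**Structural features**

The target is a ten-membered carbocycle (C1–C10) with a Z-trisubstituted enone (C4=C5–C6=O, methyl C15 on C5), an epoxide fused across C1–C10, and a second epoxide spiro at C8 whose other carbon, C11, lies outside the ring. C1 carries the acetoxymethyl group C14; C11 carries the methyl C12 and the acetoxymethyl group C13. The four stereocentres form two adjacent pairs, C1/C10 (1R,10R) and C8/C11 (8S,11S), separated only by the C9 methylene, and C1, C8 and C11 are fully substituted oxirane carbons. Re-deriving the geometry from the SMILES string shows C2 cis to C9 on the ring epoxide and C9 cis to C13 on the spiro-epoxide. Each epoxide therefore maps onto one open-chain allylic alcohol of defined geometry (C14–OH on C1=C10, C13–OH on C8=C11), and the two need oxygen delivery of opposite tartrate sense. The fragile points are the C6 ketone beta to the spiro-epoxide (base opens it by beta-elimination), the acid-labile tri- and tetrasubstituted oxiranes, the two epoxy acetates (acyl loss would allow Payne migration) and the Z-enone. The real difficulty is closing a medium ring that already holds both epoxides and a Z-trisubstituted alkene. The key step uses the C3–C4 bond: C3 is a plain methylene two atoms from the quaternary C1, and C4 is the sp2 carbon of the Z alkene, so a vinyl group on C1 and a (Z)-iodoalkene at C4=C5 can be joined by hydroboration and sp3–sp2 coupling.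

**Logic of the disconnections**

33 ⇐ 32 ⇐ 31. No skeletal bond is cut; the C6 carbonyl is traced back to a carbinol and then to a silyl ether. This keeps an enolisable ketone away from the basic ring closure. The demand is a desilylation and an oxidation that are neither acidic nor basic. For that reason the C6 silyl group is chosen as triethylsilyl rather than a bulkier one, which is a deliberate change to the precursor design.

31 ⇐ 29 (through 30). The C3–C4 bond is cut. The ring opens to an acyclic chain on which all four stereocentres already exist, and the Z alkene becomes a stereodefined iodoalkene. The forward step must hydroborate only the C1 vinyl group, must keep the alkene geometry, and must favour ring closure over oligomerisation.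

29 ⇐ 28 ⇐ 27 ⇐ 26 ⇐ 25 ⇐ 24 ⇐ 23. The C–O bonds of both oxiranes and both acetyl C–O bonds are cut, one allylic alcohol at a time. Each epoxide then comes from a reagent-controlled epoxidation of an open-chain primary allylic alcohol. The two alcohols need mirror-image tartrates, so only one may be free at a time: C13–OH stays masked as a 4-methoxybenzyl ether until the C1–C10 epoxide and its acetate are in place. The forward steps must acetylate the primary C14–OH in the presence of the secondary C6–OH, and must remove the benzyl-type ether without touching the vinyl epoxide.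

23 ⇐ 21 + 8, and 21 ⇐ 20. The C5–C15 and C4–I bonds are cut, so the iodoalkene becomes a terminal alkyne next to the free C6 carbinol. This is placed after every other organometallic step, because no vinyl iodide would survive the Grignard, organolithium and copper chemistry used earlier. The demand is an anti addition across C4≡C5 directed by the C6 alkoxide. That is why the C6 silyl ether and the alkyne silyl cap are removed together just before.

20 ⇐ 17 + 18. The C1–C2 bond is cut. The dienol becomes an internal propargylic alcohol, and anti addition of 18 fixes C2 cis to C9, the geometry the ring epoxide needs.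

17 ⇐ 15 + 16. The C9–C10 bond is cut between an allylic bromide and a terminal alkyne. An alkynyl nucleophile on an allylic halide is the polarity that keeps the skipped enyne regiochemistry; the reverse pairing (alkenyl metal on a propargylic halide) would give allenes. The demand is substitution at C9 without allylic shift.

15 ⇐ 14 ⇐ 11 ⇐ 10 ⇐ 7 + 8. The C8–C9 bond (one-carbon electrophile on a C8 alkenyl metal), the C11–C12 bond and the C8–I bond are cut. The tetrasubstituted alkene is thus made in one anti-carbomagnesiation–iodination of an alkynol, with iodine, and later C9, cis to C13. Going through the iodide allows C13–OH to be protected before C9 is introduced, so the two allylic oxygens never have to be told apart.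

7 ⇐ 5 ⇐ 4 ⇐ 1 + 2. The C11–C13 bond (hydroxymethylation of an acetylide) and the C6–C7 bond (propargylation of an ynal) are cut. This leaves two three-carbon building blocks, and it puts the C6 carbinol and a silyl-capped C4≡C5 alkyne in place from the first step.

**Other disconnections considered**

Alternative 1: The cut is C9–C10 together with the acyl C13–O bond. The silyl dienolate A1 and the 2-methylene aldehyde A2 combine under a chiral Lewis acid (hetero-Diels–Alder, or vinylogous Mukaiyama aldol with lactonisation) to give the dihydropyranone A3.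
- In its favour: C10 is set by catalysis, the six-membered lactone locks C9 cis to C13 across C8=C11, and the building blocks are simple.
- Where it is better than the chosen plan: the geometry of the tetrasubstituted alkene is guaranteed by a ring, where the chosen route spends five steps (4 to 8) on it.
- Against it, on stereochemistry: as drawn, C10 of A3 has the spatial sense opposite to C10 of the target if the C10–O bond is kept. The plan must therefore break that bond with inversion (for instance a C1 alkoxide displacing an activated C10 oxygen) or use the mirror-image catalyst.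
- Against it, on what remains: C1, C8 and C11 would then rest on substrate control; the C7 ester must be extended to C6; the lactone must be reduced and its two oxygens told apart; and no ring closure is defined.
- Mechanism: the enal A2 is a reactive acrolein-type acceptor, and the dienolate can react at the alpha or gamma carbon.
- Step economy: it converges early but should need a long endgame, so no clear gain in step count is expected.

Alternative 2: The cut is C7–C8 together with the C8–O bond of the spiro-epoxide. The Reformatsky reagent A5 adds to the ketone of the epoxy ketone A4, and the tertiary alkoxide then opens the neighbouring oxirane at C11 (Payne rearrangement) to give the spiro-epoxy ester A6.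
- In its favour: C11 is bought from the chiral pool and C8 follows by 1,2-induction. A chelate between the ketone and oxirane oxygens, attacked anti to the methyl group, leads after inversion at C11 to C9 cis to C13, which is the correct relative configuration.
- Where it is better than the chosen plan: no tetrasubstituted alkene and no second asymmetric epoxidation are needed, and the spiro-epoxide costs one step.
- Against it: the facial selectivity of a zinc enolate on an epoxy ketone is uncertain. The spiro-epoxide would then have to survive every later C–C bond formation, including building the iodoalkene or enone from the C6 ester, where the chosen route uses Grignard and organolithium reagents that an oxirane would not tolerate.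
- Ring closure: it is still needed, so the medium-ring problem is the same.
- Step economy: it should be roughly equal, with risk moved from epoxidation to functional-group compatibility.

Alternative 3: The cut is the acyl–alkenyl bond C5–C6. The thioester and (Z)-alkenylstannane ends of the seco compound A7 are coupled under palladium with a copper carboxylate (Liebeskind–Srogl) to give the protected cyclodecatrienone A8.
- In its favour: the ketone is formed directly under neutral conditions.
- Where it is better than the chosen plan: no epoxide is present during the palladium step, and the redox endgame (steps 19 and 20) is not needed.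
- Where it is equal: A7 would be built by the same carbomagnesiation chemistry, and its two allylic oxygens already carry different protecting groups.
- Against it: both asymmetric epoxidations then fall on the macrocycle, where reagent control must compete with the conformational bias of a ten-membered ring, and the enone must survive the peroxide. All four stereocentres would be set in the last steps.
- Ring strain: the closure must form a ring with four trigonal ring atoms in a row from C4 to C8, and it uses stoichiometric tin and copper.
- Step economy: comparable, but the stereochemical risk sits at the end instead of on the open chain.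

Key step: step 18

Assumption: C6 is formed racemic in step 1 and carried as a pair of epimers, because it becomes the ketone carbon; names say 6RS and SMILES leave C6 undefined (either epimer serves in the ring closure).
Assumption: aldehyde 1 is bought; it is otherwise one step from ethynyltriisopropylsilane by formylation of its lithium acetylide.
Remark: locants C1–C15 follow the target numbering in every compound; the CIP letter at C8 is S for the silyl ethers and the ketone and formally R for the free alcohol 32, with no change in geometry.

**Step 1**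
Reactants: 1 3-(triisopropylsilyl)prop-2-ynal; 2 propargyl bromide (3-bromoprop-1-yne)
Product: 4 (3RS)-1-(triisopropylsilyl)hexa-1,5-diyn-3-ol, via allenylzinc bromide 3 (not isolated)
Conditions: Zn dust, THF, 0 °C to rt; aq NH4Cl
Reagents that add atoms: none
Why: Barbier propargylation: the allenylzinc reagent adds through its gamma carbon to the aldehyde and should give the homopropargylic alcohol, forming C6–C7; C6 is racemic, which is accepted because it ends as the ketone.

**Step 2**
Reactants: 4 (3RS)-1-(triisopropylsilyl)hexa-1,5-diyn-3-ol
Product: 5 (3RS)-3-[(tert-butyldimethylsilyl)oxy]-1-(triisopropylsilyl)hexa-1,5-diyne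
Conditions: TBSCl, imidazole, DMF, rt
Reagents that add atoms: tert-butyldimethylsilyl chloride, CC(C)(C)[Si](C)(C)Cl
Why: Standard silylation of a secondary alcohol; masking the C6 oxygen stops it from directing Grignard addition to the neighbouring silylalkyne in step 4.

**Step 3**
Reactants: 5 (3RS)-3-[(tert-butyldimethylsilyl)oxy]-1-(triisopropylsilyl)hexa-1,5-diyne
Product: 7 (5RS)-5-[(tert-butyldimethylsilyl)oxy]-7-(triisopropylsilyl)hepta-2,6-diyn-1-ol, via lithium acetylide 6 (not isolated)
Conditions: n-BuLi, THF, −78 °C; (CH2O)n, −78 °C to rt
Reagents that add atoms: formaldehyde (as paraformaldehyde), C=O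
Why: Deprotonation of the only terminal alkyne and hydroxymethylation of the acetylide install C13 and the directing hydroxyl; the other alkyne is blocked by silicon.

**Step 4**
Reactants: 7 (5RS)-5-[(tert-butyldimethylsilyl)oxy]-7-(triisopropylsilyl)hepta-2,6-diyn-1-ol; 8 methylmagnesium bromide
Product: 10 (2Z,5RS)-5-[(tert-butyldimethylsilyl)oxy]-3-iodo-2-methyl-7-(triisopropylsilyl)hept-2-en-6-yn-1-ol, via magnesium chelate 9 (not isolated)
Conditions: MeMgBr (4 equiv), CuI (15 mol%), THF, −10 to 45 °C; then I2, −78 to 0 °C
Reagents that add atoms: iodine, II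
Why: Copper-catalysed anti-carbomagnesiation of a propargylic alcohol: methyl adds to C11 and magnesium ends on C8, held cis to C13 in a five-membered alkoxide chelate; iodinolysis with retention should fix the tetrasubstituted geometry with iodine (later C9) cis to C13.

**Step 5**
Reactants: 10 (2Z,5RS)-5-[(tert-butyldimethylsilyl)oxy]-3-iodo-2-methyl-7-(triisopropylsilyl)hept-2-en-6-yn-1-ol
Product: 11 (2Z,5RS)-5-[(tert-butyldimethylsilyl)oxy]-3-iodo-1-[(4-methoxybenzyl)oxy]-2-methyl-7-(triisopropylsilyl)hept-2-en-6-yne
Conditions: NaH, PMBCl, Bu4NI (cat.), THF–DMF, 0 °C to rt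
Reagents that add atoms: 4-methoxybenzyl chloride, COc1ccc(CCl)cc1
Why: Williamson etherification of the primary allylic alkoxide; the ether survives all later organometallic and fluoride steps and is removed oxidatively in step 15.

**Step 6**
Reactants: 11 (2Z,5RS)-5-[(tert-butyldimethylsilyl)oxy]-3-iodo-1-[(4-methoxybenzyl)oxy]-2-methyl-7-(triisopropylsilyl)hept-2-en-6-yne
Product: 14 (2Z)-2-{(2RS)-2-[(tert-butyldimethylsilyl)oxy]-4-(triisopropylsilyl)but-3-yn-1-yl}-4-[(4-methoxybenzyl)oxy]-3-methylbut-2-en-1-ol, via vinyllithium 12 (not isolated), via enal 13 (not isolated)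
Conditions: t-BuLi (2.1 equiv), Et2O, −78 °C; DMF, −78 °C; then MeOH, NaBH4, 0 °C
Reagents that add atoms: N,N-dimethylformamide, CN(C)C=O
Why: Iodine–lithium exchange is stereoretentive and faster than any deprotonation at −78 °C; formylation and in-flask borohydride reduction should deliver C9 as a hydroxymethyl group cis to C13.

**Step 7**
Reactants: 14 (2Z)-2-{(2RS)-2-[(tert-butyldimethylsilyl)oxy]-4-(triisopropylsilyl)but-3-yn-1-yl}-4-[(4-methoxybenzyl)oxy]-3-methylbut-2-en-1-ol
Product: 15 (2Z)-allylic bromide corresponding to 14 (C9 hydroxyl replaced by bromine)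
Conditions: CBr4, PPh3, 2,6-lutidine, CH2Cl2, −20 to 0 °C
Reagents that add atoms: carbon tetrabromide, BrC(Br)(Br)Br
Why: Appel bromination of a primary allylic alcohol under buffered conditions; substitution at the primary carbon should leave the alkene geometry untouched, and the bromide is used at once.

**Step 8**
Reactants: 15 (2Z)-allylic bromide corresponding to 14; 16 prop-2-yn-1-ol
Product: 17 (5E)-5-{(2RS)-2-[(tert-butyldimethylsilyl)oxy]-4-(triisopropylsilyl)but-3-yn-1-yl}-7-[(4-methoxybenzyl)oxy]-6-methylhept-5-en-2-yn-1-ol (C9 cis to C13)
Conditions: CuI, K2CO3, DMF, rt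
Reagents that add atoms: none
Why: Copper-mediated coupling of a terminal alkyne with an allylic bromide forms C9–C10; attack at the primary carbon is expected because the alternative allylic terminus (C11) is fully substituted, and the free hydroxyl of 16 is tolerated and is needed in step 9.

**Step 9**
Reactants: 17 skipped enynol from step 8; 18 vinylmagnesium bromide
Product: 20 (2E,5E)-2-ethenyl-5-{(2RS)-2-[(tert-butyldimethylsilyl)oxy]-4-(triisopropylsilyl)but-3-yn-1-yl}-7-[(4-methoxybenzyl)oxy]-6-methylhepta-2,5-dien-1-ol, via magnesium chelate 19 (not isolated)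
Conditions: CH2=CHMgBr (5 equiv), THF, reflux; aq NH4Cl
Reagents that add atoms: none
Why: Alkoxide-directed anti-carbomagnesiation of an internal propargylic alcohol: vinyl adds to C1 and magnesium sits on C10 cis to C14, so protonation should give H-10 cis to C14 and the vinyl group cis to C9, the geometry the ring epoxide requires.

**Step 10**
Reactants: 20 dienol from step 9
Product: 21 (2E,5E)-2-ethenyl-5-[(2RS)-2-hydroxybut-3-yn-1-yl]-7-[(4-methoxybenzyl)oxy]-6-methylhepta-2,5-dien-1-ol
Conditions: Bu4NF (3 equiv), THF, 0 °C to rt
Reagents that add atoms: none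
Why: Fluoride cleaves the Si–O bond at C6 and the Si–C(sp) bond at C4 in one operation, freeing exactly the propargylic alcohol and terminal alkyne that step 11 needs; the benzyl-type ether is inert.

**Step 11**
Reactants: 21 diol alkyne from step 10; 8 methylmagnesium bromide
Product: 23 (2E,5E)-2-ethenyl-5-[(2RS,3Z)-2-hydroxy-4-iodo-3-methylbut-3-en-1-yl]-7-[(4-methoxybenzyl)oxy]-6-methylhepta-2,5-dien-1-ol, via magnesium chelate 22 (not isolated)
Conditions: MeMgBr (5 equiv), CuI (20 mol%), THF, −10 °C to rt; then I2, −78 to 0 °C; aq Na2S2O3
Reagents that add atoms: iodine, II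
Why: Copper-catalysed anti-carbomagnesiation of a secondary propargylic alcohol: methyl (C15) adds to C5 and magnesium on C4 is chelated by the C6 alkoxide, so iodinolysis should give the (Z)-iodoalkene with iodine cis to C6; the C14 alkoxide is a spectator and this is the last organometallic step, so the iodide meets no further carbanion chemistry.

**Step 12**
Reactants: 23 (4Z)-iodoalkene diol from step 11
Product: 24 (1R,10R)-vinyl epoxy alcohol: C14 alcohol on the C1–C10 oxirane; C8=C11 with C9 cis to C13; C13 4-methoxybenzyl ether; C6 hydroxyl (6RS); (4Z)-iodoalkene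
Conditions: Ti(OiPr)4 (1.2 equiv), D-(−)-diisopropyl tartrate (1.4 equiv), t-BuOOH, 4 Å MS, CH2Cl2, −20 °C
Reagents that add atoms: tert-butyl hydroperoxide, CC(C)(C)OO
Why: Sharpless asymmetric epoxidation under reagent control: D-(−)-tartrate gives the mirror image of the (2S,3S) outcome that L-(+)-tartrate gives with E-allylic alcohols, which sets (1R,10R); only the allylic C1=C10 bond should react, since the vinyl group is homoallylic, the iodoalkene is electron-poor and the other allylic oxygen is etherified.

**Step 13**
Reactants: 24 (1R,10R)-vinyl epoxy alcohol from step 12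
Product: 25 C14 acetate of 24 (C6 hydroxyl free)
Conditions: AcCl (1.05 equiv), 2,4,6-collidine, CH2Cl2, −78 °C
Reagents that add atoms: acetyl chloride, CC(Cl)=O
Why: Kinetically selective acetylation of a primary hydroxyl over a hindered secondary allylic one with acetyl chloride and a hindered pyridine base at low temperature.

**Step 14**
Reactants: 25 C14 acetate from step 13
Product: 26 C6 triethylsilyl ether of 25
Conditions: Et3SiCl, imidazole, CH2Cl2, 0 °C
Reagents that add atoms: chlorotriethylsilane, CC[Si](Cl)(CC)CC
Why: Mild silylation of the remaining secondary alcohol under non-acidic conditions that the vinyl epoxide and acetate tolerate; triethylsilyl is chosen so that it can later be removed at 0 °C.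

**Step 15**
Reactants: 26 C6 triethylsilyl ether from step 14
Product: 27 C13 allylic alcohol: (1R,10R)-vinyl epoxide; C14 acetate; C6 triethylsilyl ether; C8=C11 with C9 cis to C13; (4Z)-iodoalkene
Conditions: DDQ, CH2Cl2–pH 7 buffer, 0 °C
Reagents that add atoms: none
Why: Oxidative cleavage of the 4-methoxybenzyl ether by hydride abstraction and hydrolysis of the oxocarbenium ion; the buffered, neutral medium should spare the epoxide, the silyl ether and the acetate.

**Step 16**
Reactants: 27 C13 allylic alcohol from step 15
Product: 28 (1R,8S,10R,11S)-bis-epoxide with free C13 hydroxyl: C14 acetate; C6 triethylsilyl ether; C1 vinyl; (4Z)-iodoalkene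
Conditions: Ti(OiPr)4 (1.0 equiv), L-(+)-diisopropyl tartrate (1.2 equiv), t-BuOOH, 4 Å MS, CH2Cl2, −20 °C
Reagents that add atoms: tert-butyl hydroperoxide, CC(C)(C)OO
Why: Sharpless asymmetric epoxidation of the only free allylic alcohol: L-(+)-tartrate delivers oxygen to the face that gives (8S,11S), and the alkene geometry places C9 cis to C13 on the new oxirane; this is the tartrate sense opposite to step 12.

**Step 17**
Reactants: 28 bis-epoxy alcohol from step 16
Product: 29 bis-epoxy vinyl iodide: (1R,8S,10R,11S)-diacetate with C1 vinyl group; C6 triethylsilyl ether (6RS); (4Z)-iodoalkene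
Conditions: Ac2O, pyridine, DMAP (cat.), CH2Cl2, 0 °C
Reagents that add atoms: acetic anhydride, CC(=O)OC(C)=O
Why: Acetylation of the primary epoxy alcohol under basic, non-nucleophilic conditions; capping the hydroxyl at once removes the possibility of Payne migration.

**Step 18**
Reactants: 29 bis-epoxy vinyl iodide from step 17
Product: 31 C6 triethylsilyloxy bis-epoxy macrocycle (ten-membered ring closed at C3–C4; 4Z; 6RS), via alkylborane 30 (not isolated)
Conditions: 9-BBN dimer, THF, 0 °C to rt; then aq Cs2CO3; slow addition to Pd(dppf)Cl2 (20 mol%), AsPh3 (40 mol%), Cs2CO3, DMF–THF–H2O, rt, ca. 2 mM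
Reagents that add atoms: none
Why: 9-BBN adds syn and anti-Markovnikov to the monosubstituted C2=C3 bond only and places boron on C3, the trisubstituted iodoalkene, the esters and the oxiranes reacting far more slowly. Aqueous Cs2CO3 then destroys residual B–H and forms the hydroxyborate before any palladium is present, so zerovalent palladium never meets a vinyl epoxide. Zerovalent palladium formed from Pd(dppf)Cl2 inserts into the C4–I bond with retention, the borate transfers the primary C3 alkyl group, and reductive elimination forms C3–C4. The closest known reaction type is the B-alkyl Suzuki–Miyaura macrocyclisation of a 9-BBN alkylborane with a vinyl iodide. The ten-membered ring closes by reductive elimination from an eleven-membered alkyl(alkenyl)palladium chelate, an intramolecular sp3–sp2 cross-coupling run with slow addition at high dilution to favour closure over oligomerisation. No stereocentre is created, and the Z geometry of C4=C5 is carried over because oxidative addition and reductive elimination are stereoretentive. The selectivities needed are chemoselective hydroboration (secured by the steric bias of 9-BBN), survival of both acetates (carbonate base at room temperature) and survival of the oxiranes (no acid, and C6 masked as a silyl ether so that no enolisable ketone lies beta to the spiro-epoxide).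

**Step 19**
Reactants: 31 C6 triethylsilyloxy bis-epoxy macrocycle
Product: 32 C6 alcohol of the bis-epoxy macrocycle (6RS)
Conditions: HF·pyridine, excess pyridine, THF, 0 °C
Reagents that add atoms: none
Why: Buffered fluoride cleavage of a secondary triethylsilyl ether; the excess pyridine keeps the medium from opening the oxiranes or cleaving the acetates.

**Step 20**
Reactants: 32 C6 alcohol of the bis-epoxy macrocycle
Product: 33 CNP0185847.4 (target)
Conditions: Dess–Martin periodinane, NaHCO3, CH2Cl2, 0 °C to rt
Reagents that add atoms: none
Why: Dess–Martin oxidation of the secondary allylic alcohol under bicarbonate buffer should give the Z-enone without epimerisable centres and without base-induced opening of the beta spiro-epoxide; both C6 epimers converge on one ketone.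

**Compound list**

1 | 3-(triisopropylsilyl)prop-2-ynal | O=CC#C[Si](C(C)C)(C(C)C)C(C)C | starting material
2 | propargyl bromide | C#CCBr | starting material
3 | allenylzinc bromide | C=C=C[Zn]Br | intermediate
4 | (3RS)-1-(triisopropylsilyl)hexa-1,5-diyn-3-ol | C#CCC(O)C#C[Si](C(C)C)(C(C)C)C(C)C | intermediate
5 | (3RS)-3-[(tert-butyldimethylsilyl)oxy]-1-(triisopropylsilyl)hexa-1,5-diyne | C#CCC(O[Si](C)(C)C(C)(C)C)C#C[Si](C(C)C)(C(C)C)C(C)C | intermediate
6 | lithium acetylide of 5 | [Li]C#CCC(O[Si](C)(C)C(C)(C)C)C#C[Si](C(C)C)(C(C)C)C(C)C | intermediate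
7 | (5RS)-5-[(tert-butyldimethylsilyl)oxy]-7-(triisopropylsilyl)hepta-2,6-diyn-1-ol | OCC#CCC(O[Si](C)(C)C(C)(C)C)C#C[Si](C(C)C)(C(C)C)C(C)C | intermediate
8 | methylmagnesium bromide | C[Mg]Br | starting material
9 | cyclic vinylmagnesium alkoxide from 7 (Mg on C8, methyl on C11) | CC1=C(CC(O[Si](C)(C)C(C)(C)C)C#C[Si](C(C)C)(C(C)C)C(C)C)[Mg]OC1 | intermediate
10 | (2Z,5RS)-5-[(tert-butyldimethylsilyl)oxy]-3-iodo-2-methyl-7-(triisopropylsilyl)hept-2-en-6-yn-1-ol | OC/C(C)=C(\I)CC(O[Si](C)(C)C(C)(C)C)C#C[Si](C(C)C)(C(C)C)C(C)C | intermediate
11 | 4-methoxybenzyl ether of 10 | COc1ccc(COC/C(C)=C(\I)CC(O[Si](C)(C)C(C)(C)C)C#C[Si](C(C)C)(C(C)C)C(C)C)cc1 | intermediate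
12 | C8 vinyllithium from 11 | COc1ccc(COC/C(C)=C(\[Li])CC(O[Si](C)(C)C(C)(C)C)C#C[Si](C(C)C)(C(C)C)C(C)C)cc1 | intermediate
13 | (Z)-enal, C9 formyl cis to C13 | COc1ccc(COC/C(C)=C(\C=O)CC(O[Si](C)(C)C(C)(C)C)C#C[Si](C(C)C)(C(C)C)C(C)C)cc1 | intermediate
14 | (2Z)-2-{(2RS)-2-[(tert-butyldimethylsilyl)oxy]-4-(triisopropylsilyl)but-3-yn-1-yl}-4-[(4-methoxybenzyl)oxy]-3-methylbut-2-en-1-ol | COc1ccc(COC/C(C)=C(\CO)CC(O[Si](C)(C)C(C)(C)C)C#C[Si](C(C)C)(C(C)C)C(C)C)cc1 | intermediate
15 | (2Z)-allylic bromide corresponding to 14 | COc1ccc(COC/C(C)=C(\CBr)CC(O[Si](C)(C)C(C)(C)C)C#C[Si](C(C)C)(C(C)C)C(C)C)cc1 | intermediate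
16 | prop-2-yn-1-ol | C#CCO | starting material
17 | (5E)-5-{(2RS)-2-[(tert-butyldimethylsilyl)oxy]-4-(triisopropylsilyl)but-3-yn-1-yl}-7-[(4-methoxybenzyl)oxy]-6-methylhept-5-en-2-yn-1-ol | COc1ccc(COC/C(C)=C(\CC#CCO)CC(O[Si](C)(C)C(C)(C)C)C#C[Si](C(C)C)(C(C)C)C(C)C)cc1 | intermediate
18 | vinylmagnesium bromide | C=C[Mg]Br | starting material
19 | cyclic vinylmagnesium alkoxide from 17 (Mg on C10, vinyl on C1) | C=CC1=C(C/C(CC(O[Si](C)(C)C(C)(C)C)C#C[Si](C(C)C)(C(C)C)C(C)C)=C(/C)COCc2ccc(OC)cc2)[Mg]OC1 | intermediate
20 | (2E,5E)-2-ethenyl-5-{(2RS)-2-[(tert-butyldimethylsilyl)oxy]-4-(triisopropylsilyl)but-3-yn-1-yl}-7-[(4-methoxybenzyl)oxy]-6-methylhepta-2,5-dien-1-ol | OC/C(C=C)=C/C/C(CC(O[Si](C)(C)C(C)(C)C)C#C[Si](C(C)C)(C(C)C)C(C)C)=C(/C)COCc1ccc(OC)cc1 | intermediate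
21 | (2E,5E)-2-ethenyl-5-[(2RS)-2-hydroxybut-3-yn-1-yl]-7-[(4-methoxybenzyl)oxy]-6-methylhepta-2,5-dien-1-ol | OC/C(C=C)=C/C/C(CC(O)C#C)=C(/C)COCc1ccc(OC)cc1 | intermediate
22 | magnesium chelate from 21 (Mg on C4 bound to O6, methyl on C5, C14 bromomagnesium alkoxide) | CC1=C[Mg]OC1C/C(=C(\C)COCc2ccc(OC)cc2)C/C=C(\C=C)CO[Mg]Br | intermediate
23 | (2E,5E)-2-ethenyl-5-[(2RS,3Z)-2-hydroxy-4-iodo-3-methylbut-3-en-1-yl]-7-[(4-methoxybenzyl)oxy]-6-methylhepta-2,5-dien-1-ol | I/C=C(/C)C(O)C/C(=C(\C)COCc1ccc(OC)cc1)C/C=C(\C=C)CO | intermediate
24 | (1R,10R)-vinyl epoxy alcohol (C14 OH; C13 OPMB; C6 OH, 6RS; 4Z iodoalkene) | I/C=C(/C)C(O)C/C(=C(\C)COCc1ccc(OC)cc1)C[C@H]2O[C@]2(C=C)CO | intermediate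
25 | C14 acetate of 24 | I/C=C(/C)C(O)C/C(=C(\C)COCc1ccc(OC)cc1)C[C@H]2O[C@]2(C=C)COC(C)=O | intermediate
26 | C6 triethylsilyl ether of 25 | I/C=C(/C)C(O[Si](CC)(CC)CC)C/C(=C(\C)COCc1ccc(OC)cc1)C[C@H]2O[C@]2(C=C)COC(C)=O | intermediate
27 | C13 allylic alcohol from 26 | I/C=C(/C)C(O[Si](CC)(CC)CC)C/C(=C(\C)CO)C[C@H]2O[C@]2(C=C)COC(C)=O | intermediate
28 | (1R,8S,10R,11S)-bis-epoxide with free C13 hydroxyl | I/C=C(/C)C(O[Si](CC)(CC)CC)C[C@]3(C[C@H]1O[C@]1(C=C)COC(C)=O)O[C@@]3(C)CO | intermediate
29 | bis-epoxy vinyl iodide with terminal vinyl group (C6 triethylsilyl ether, 6RS) | I/C=C(/C)C(O[Si](CC)(CC)CC)C[C@]3(C[C@H]1O[C@]1(C=C)COC(C)=O)O[C@@]3(C)COC(C)=O | intermediate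
30 | C3 B-alkyl-9-borabicyclo[3.3.1]nonane from 29 | I/C=C(/C)C(O[Si](CC)(CC)CC)C[C@]3(C[C@H]1O[C@]1(CCB4C5CCCC4CCC5)COC(C)=O)O[C@@]3(C)COC(C)=O | intermediate
31 | C6 triethylsilyloxy bis-epoxy macrocycle (4Z, 6RS) | CC(=O)OC[C@]12CC/C=C(/C)C(O[Si](CC)(CC)CC)C[C@]3(C[C@H]1O2)O[C@@]3(C)COC(C)=O | intermediate
32 | C6 alcohol of the bis-epoxy macrocycle (6RS) | CC(=O)OC[C@]12CC/C=C(/C)C(O)C[C@]3(C[C@H]1O2)O[C@@]3(C)COC(C)=O | intermediate
33 | CNP0185847.4, (1R,8S,10R,11S,4Z)-bis-epoxy cyclodecenone diacetate | CC(=O)OC[C@]12CC/C=C(/C)C(=O)C[C@]3(C[C@H]1O2)O[C@@]3(C)COC(C)=O | target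

**Step count and least certain steps**

Total step count: 20. Longest linear sequence: 20 steps (1 to 33); the route is fully linear, and the other building blocks (2, 8, 16, 18) are bought.

Step 18 (key step). The most likely failure is that ring closure to a strained ten-membered ring loses to intermolecular coupling and to protodeboronation. Second to that, the hydroxyborate may attack the oxirane carbon C1 three atoms away, or the acetates may hydrolyse in the aqueous base. Fallback, from 29 back to 31: hydroborate as before and oxidise (NaBO3) to the C3 primary alcohol F1; convert it to the primary iodide F2 (I2, PPh3, imidazole); insert zinc into the alkyl C–I bond only (Zn dust, LiCl, THF) to give the alkylzinc iodide F3; close C3–C4 by intramolecular Negishi coupling with a zerovalent palladium catalyst, Pd(PPh3)4, at high dilution. This avoids the borate and the aqueous base altogether.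

Step 11. The late carbomagnesiation may stall because the terminal alkyne is deprotonated faster than it is carbometalated. The iodine quench may also engage the diene and the alkoxides (iodoetherification). Fallback, from 21 back to 23: silylate both hydroxyls (Et3SiCl, imidazole) to the bis-triethylsilyl ether F4; hydrate the terminal alkyne in the Markovnikov sense (Ph3PAuNTf2, aqueous dioxane) to the methyl ketone F5; carry out a Stork–Zhao olefination with the ylide from (iodomethyl)triphenylphosphonium iodide to the iodoalkene F6; remove both silyl groups with buffered HF·pyridine. The known weakness is incomplete Z selectivity on a ketone, so the isomers would have to be separated.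

Step 9. Addition of the vinyl Grignard reagent to the internal alkynol may be incomplete at temperatures the substrate tolerates, and the hot basic medium may isomerise the skipped enyne. Fallback, from 17 back to 20: hydroxyl-directed trans-hydrostannation (Bu3SnH, [Cp*RuCl]4) to the (Z)-alkenylstannane F7 with tin on C1, then Stille coupling with vinyl bromide (Pd(PPh3)4, CuI), which puts the vinyl group on C1 with retention.

Step 8. The allylic bromide may be lost through participation of the neighbouring cis benzyl-type ether oxygen (closure to a dihydrofuran), or the copper intermediate may scramble the regiochemistry or the alkene geometry. Fallback, from 15 back to 17: direct SN2 alkylation of the lithium acetylide of tetrahydropyranyl-protected propargyl alcohol (THF–DMPU, −78 °C) to the tetrahydropyranyl ether F8, then PPTS in methanol.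

Step 13. Discrimination between the neopentyl-type primary hydroxyl and the secondary allylic hydroxyl may be insufficient, leading to bis-acetylation or acetylation at the wrong site. Fallback, from 24 back to 26: silylate both hydroxyls (excess Et3SiCl) to the bis-silyl ether F9; cleave only the primary silyl ether (HF·pyridine, pyridine, −20 °C) to the C14 alcohol F10; acetylate (Ac2O, pyridine). Differentiation then rests on silyl ether lability and not on acylation rate.

**Further compounds**

F1 | step 18 | C3 primary alcohol from hydroboration–oxidation of 29 | I/C=C(/C)C(O[Si](CC)(CC)CC)C[C@]3(C[C@H]1O[C@]1(CCO)COC(C)=O)O[C@@]3(C)COC(C)=O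
F2 | step 18 | C3 primary iodide | I/C=C(/C)C(O[Si](CC)(CC)CC)C[C@]3(C[C@H]1O[C@]1(CCI)COC(C)=O)O[C@@]3(C)COC(C)=O
F3 | step 18 | C3 alkylzinc iodide | I/C=C(/C)C(O[Si](CC)(CC)CC)C[C@]3(C[C@H]1O[C@]1(CC[Zn]I)COC(C)=O)O[C@@]3(C)COC(C)=O
F4 | step 11 | bis-triethylsilyl ether of 21 | CC[Si](CC)(CC)OC/C(C=C)=C/C/C(CC(O[Si](CC)(CC)CC)C#C)=C(/C)COCc1ccc(OC)cc1
F5 | step 11 | methyl ketone from hydration of F4 | CC[Si](CC)(CC)OC/C(C=C)=C/C/C(CC(O[Si](CC)(CC)CC)C(C)=O)=C(/C)COCc1ccc(OC)cc1
F6 | step 11 | bis-triethylsilyl ether of 23 | I/C=C(/C)C(O[Si](CC)(CC)CC)C/C(=C(\C)COCc1ccc(OC)cc1)C/C=C(\C=C)CO[Si](CC)(CC)CC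
F7 | step 9 | (Z)-alkenylstannane from 17 (tributyltin on C1) | OC/C([Sn](CCCC)(CCCC)CCCC)=C/C/C(CC(O[Si](C)(C)C(C)(C)C)C#C[Si](C(C)C)(C(C)C)C(C)C)=C(/C)COCc1ccc(OC)cc1
F8 | step 8 | tetrahydropyranyl ether of 17 | COc1ccc(COC/C(C)=C(\CC#CCOC2CCCCO2)CC(O[Si](C)(C)C(C)(C)C)C#C[Si](C(C)C)(C(C)C)C(C)C)cc1
F9 | step 13 | bis-triethylsilyl ether of 24 | I/C=C(/C)C(O[Si](CC)(CC)CC)C/C(=C(\C)COCc1ccc(OC)cc1)C[C@H]2O[C@]2(C=C)CO[Si](CC)(CC)CC
F10 | step 13 | C6 triethylsilyl ether of 24 with free C14 hydroxyl | I/C=C(/C)C(O[Si](CC)(CC)CC)C/C(=C(\C)COCc1ccc(OC)cc1)C[C@H]2O[C@]2(C=C)CO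
A1 | alternative 1 | methyl 4-[(tert-butyldimethylsilyl)oxy]-4-methoxy-3-methyl-2-methylidenebut-3-enoate | C=C(C(=O)OC)C(C)=C(OC)O[Si](C)(C)C(C)(C)C
A2 | alternative 1 | 4-(1,3-dioxolan-2-yl)-2-methylidenebutanal | O=CC(=C)CCC1OCCO1
A3 | alternative 1 | dihydropyranone with C7 ester | COC(=O)C1=C(C)C(=O)O[C@H](C(=C)CCC2OCCO2)C1
A4 | alternative 2 | 3-[(tert-butyldimethylsilyl)oxy]-1-[(2R)-2-methyloxiran-2-yl]propan-1-one | C[C@@]1(CO1)C(=O)CCO[Si](C)(C)C(C)(C)C
A5 | alternative 2 | bromo(2-tert-butoxy-2-oxoethyl)zinc | CC(C)(C)OC(=O)C[Zn]Br
A6 | alternative 2 | spiro-epoxy ester with free C13 hydroxyl | CC(C)(C)OC(=O)C[C@]1(CCO[Si](C)(C)C(C)(C)C)O[C@@]1(C)CO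
A7 | alternative 3 | seco S-phenyl thioester with (Z)-tributylstannyl alkene | CCCC[Sn](CCCC)(CCCC)/C(C)=C\CC/C(CO[Si](C)(C)C(C)(C)C)=C\C/C(=C(/C)COCc1ccc(OC)cc1)CC(=O)Sc2ccccc2
A8 | alternative 3 | protected cyclodecatrienone | CC(C)(C)[Si](C)(C)OC/C1=C/C/C(=C(/C)COCc2ccc(OC)cc2)CC(=O)/C(C)=C\CC1
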